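The route rests on one disconnection, the C8–C9 bond of ring B. Ring B carries the exocyclic C8=C17 methylene next to C9, which bears the C11H2–C12 arm: exactly what results when a C8 alkenyl unit adds to C9 of a C9=C11 enoate. A nickel-catalysed cathodic cyclisation of a ring A seco precursor therefore closes ring B, sets C9 and places the methylene in one operation. The precursor is ring A of podocarpic acid, intact at C4, C5 and C10, with a 3-bromobut-3-enyl arm on C5 and an E-enoate on C10; its C19 acid is held as a fluoride-labile 2-(trimethylsilyl)ethyl ester so that it can be freed at the end.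

Key step: step 9

Remark (assumption): the target is taken as the open (Z)-γ-hydroxy acid; it is therefore released last under basic conditions and brought only to about pH 4 in the cold, because stronger acid or heat would close the 15,12-lactone.

Remark (conventions): labdane numbering is used for all compounds, ring-opened ones included. Every compound keeps the ring A configuration of podocarpic acid (C4: α-CH3 and β-carboxyl C19; C5: α-H; C10: β-CH3). TMSE = 2-(trimethylsilyl)ethyl; TBS = tert-butyldimethylsilyl.

Step 1
Reactants: 1 podocarpic acid; 2 2-(trimethylsilyl)ethanol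
Product: 3 TMSE podocarpate
Conditions: PPh3, DIAD, THF, 0 °C → rt
Reagents that add atoms: 2-(trimethylsilyl)ethanol, OCC[Si](C)(C)C
Why: Mitsunobu esterification, in which the carboxylic acid (far more acidic than the phenol) is alkylated at oxygen by the activated primary alcohol, so the hindrance of the axial C19 carbonyl does not matter, and the resulting ester can later be removed by fluoride at silicon instead of by attack at that hindered carbonyl.

Step 2
Reactants: 3 TMSE podocarpate
Product: 4 ring A diacid (C8 and C9 acids)
Conditions: O3, CH2Cl2–MeOH, −78 °C; then 30% H2O2, aq. NaOH, 0 °C → rt; HCl to pH 3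
Reagents that add atoms: ozone, [O-][O+]=O; hydrogen peroxide, OO
Why: Exhaustive ozonolysis of the electron-rich phenol ring C followed by oxidative cleavage of the α-dicarbonyl fragments should leave C8 and C9 as carboxylic acids, while ring A and its three stereocentres carry no oxidisable group.

Step 3
Reactants: 4 ring A diacid
Product: 5 C8 methyl ester C9 acid
Conditions: MeOH, H2SO4 (cat.), rt
Reagents that add atoms: methanol, CO
Why: Fischer esterification is highly sensitive to hindrance, so only the unbranched C8 acid should be esterified whereas the C9 acid on quaternary C10 and the C19 ester on quaternary C4 are left alone.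

Step 4
Reactants: 5 C8 methyl ester C9 acid
Product: 6 C9 hydroxy C8 methyl ester
Conditions: BH3·THF, THF, 0 °C → rt
Reagents that add atoms: none
Why: Borane reduces a free carboxylic acid through its acyloxyborane much faster than it touches esters, which should convert the C9 acid into the neopentyl C9 alcohol chemoselectively.

Step 5
Reactants: 6 C9 hydroxy C8 methyl ester; 7 dimethyl (1-diazo-2-oxopropyl)phosphonate
Product: 9 alkynol, via hydroxy aldehyde 8 (not isolated)
Conditions: i-Bu2AlH (2.2 equiv), CH2Cl2, −78 °C; MeOH, −78 → 0 °C; then 7, K2CO3, MeOH, rt; aq. potassium sodium tartrate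
Reagents that add atoms: dimethyl (1-diazo-2-oxopropyl)phosphonate, CC(=O)C(=[N+]=[N-])P(=O)(OC)OC
Why: Partial reduction of the unhindered methyl ester stops at the aluminium hemiacetal at −78 °C, and the aldehyde freed by methanol is homologated in the same flask by the Ohira–Bestmann (Seyferth–Gilbert) reaction, which makes C8 the internal carbon of a terminal alkyne and adds C17.

Step 6
Reactants: 9 alkynol
Product: 10 alkynyl aldehyde
Conditions: Dess–Martin periodinane, CH2Cl2, rt
Reagents that add atoms: none
Why: Dess–Martin oxidation of the neopentyl primary alcohol gives the C9 aldehyde, which cannot enolise or epimerise because C10 is quaternary.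

Step 7
Reactants: 10 alkynyl aldehyde; 11 trimethyl phosphonoacetate
Product: 12 enyne ester
Conditions: 11, NaH, THF, 0 °C; then 10, 0 → 40 °C
Reagents that add atoms: trimethyl phosphonoacetate, COC(=O)CP(=O)(OC)OC
Why: Horner–Wadsworth–Emmons olefination with a stabilised phosphonate anion should give the E-enoate (C9=C11 with C12 as ester carbon), the bulky quaternary C10 reinforcing the E preference, and the preformed anion is too weak a base to deprotonate the alkyne.

Step 8
Reactants: 12 enyne ester
Product: 14 8-bromo seco dienoate (key-step precursor), via bromoalkenylborane 13 (not isolated)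
Conditions: B-Br-9-BBN, CH2Cl2, 0 °C; then AcOH, 0 °C → rt; ethanolamine work-up
Reagents that add atoms: B-bromo-9-borabicyclo[3.3.1]nonane, BrB1C2CCCC1CCC2
Why: cis-Bromoboration of the terminal alkyne places bromine on the internal carbon C8 and boron on C17, and protodeboronation with acetic acid then leaves the 2-bromo-1-alkene (net Markovnikov hydrobromination), while the electron-poor enoate and the hindered ester should not react with the haloborane.

Step 9
Reactants: 14 8-bromo seco dienoate
Product: 15 12-methyl 19-TMSE 13,14,15,16-tetranorlabd-8(17)-ene-12,19-dioate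
Conditions: NiBr2(bpy) (15 mol%), Bu4NBF4, DMF–pyridine (9:1), 0.02 M, undivided cell, Fe rod anode, Ni foam cathode, constant current (about 2.5 F/mol), 50 °C; aq. NH4Cl
Reagents that add atoms: none
Why: Electrons from the cathode reduce divalent nickel to zerovalent nickel, which inserts into the C8–Br bond; the C8 alkenylnickel adds across the tethered C9=C11 enoate to form C8–C9, and the metal enolate is protonated at C11 by traces of water or on work-up while the iron anode balances the charge and takes up bromide. The closest known reaction type is the nickel-catalysed electroreductive conjugate addition of alkenyl and aryl halides to acrylates, enones and unsaturated nitriles, used here in its intramolecular form. Ring B closes in the 6-exo-trig mode, C8 attacking C9 with C11 left outside the ring, which is preferred over 7-endo attack at C11 because C9 is the electrophilic β-carbon of the enoate. The one new stereocentre, C9, is controlled by C5 and C10 of ring A: their two arms are trans and equatorial, so a chair-like transition state should lead to the trans-decalin with the C11 arm equatorial and H9 axial on the α face, anti to the axial C10 methyl. The step needs cyclisation to outrun hydrodebromination and alkenyl homocoupling, which the short tether, high dilution and the lack of acidic protons in 14 should secure, and it needs the alkene to stay exocyclic, which is inherent because C8=C17 is the original bromoalkene and is never part of an elimination.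

Step 10
Reactants: 15 12-methyl 19-TMSE 13,14,15,16-tetranorlabd-8(17)-ene-12,19-dioate
Product: 16 C12 Weinreb amide
Conditions: MeNH(OMe)·HCl, i-PrMgCl, THF, −20 → 0 °C
Reagents that add atoms: N,O-dimethylhydroxylamine hydrochloride, CNOC.Cl
Why: The chloromagnesium amide of N,O-dimethylhydroxylamine aminolyses the unhindered C12 methyl ester directly (Weinreb amide formation from an ester), whereas the axial C19 ester on quaternary C4 should be inert to it.

Step 11
Reactants: 16 C12 Weinreb amide; 17 (trimethylsilyl)acetylene
Product: 18 silylalkynyl ketone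
Conditions: 17, n-BuLi, THF, −78 °C; then 16, −78 → 0 °C; aq. NH4Cl
Reagents that add atoms: (trimethylsilyl)acetylene, C#C[Si](C)(C)C
Why: Weinreb ketone synthesis, in which the lithium acetylide adds once and the chelated tetrahedral intermediate collapses to the alkynyl ketone only on work-up.

Step 12
Reactants: 18 silylalkynyl ketone
Product: 20 (12S) terminal propargylic alcohol, via silylated alkynol 19 (not isolated)
Conditions: Ru[(S,S)-TsDPEN](p-cymene) (2 mol%), i-PrOH, rt; then K2CO3, MeOH, rt
Reagents that add atoms: none
Why: Noyori asymmetric transfer hydrogenation of an alkynyl ketone, in which the (S,S) catalyst should deliver hydride to the carbonyl face that gives the (12S) carbinol under reagent control (the alkyne acts as the unsaturated group in the transition state and the nearest stereocentre, C9, is too remote to interfere), followed by base-catalysed methanolysis of the alkynyl C–Si bond.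

Step 13
Reactants: 20 (12S) terminal propargylic alcohol
Product: 21 (12S) TBS ether
Conditions: TBSCl, imidazole, DMF, rt
Reagents that add atoms: tert-butyldimethylsilyl chloride, CC(C)(C)[Si](C)(C)Cl
Why: Standard silylation of the secondary propargylic alcohol masks the hydroxyl for the lithiation that follows and keeps C12 from lactonising before the end.

Step 14
Reactants: 21 (12S) TBS ether; 22 methyl chloroformate
Product: 23 ynoate
Conditions: n-BuLi, THF, −78 °C; then 22, −78 → −20 °C
Reagents that add atoms: methyl chloroformate, COC(=O)Cl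
Why: Deprotonation of the terminal alkyne and C-acylation of the lithium acetylide with the chloroformate install C15 as the ynoate, the hindered C19 ester being untouched at −78 °C.

Step 15
Reactants: 23 ynoate
Product: 24 (12S,13Z) enoate
Conditions: Me2CuLi (from CuI and 2 MeLi), THF, −78 °C; MeOH then aq. NH4Cl at −78 °C
Reagents that add atoms: lithium dimethylcuprate, [Li+].C[Cu-]C
Why: Conjugate addition of the Gilman cuprate to the ynoate is a syn carbocupration, and protonation of the alkenylcopper at −78 °C with retention places the new C16 methyl cis to H14, which is the 13Z geometry (C12 cis to the C15 ester).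

Step 16
Reactants: 24 (12S,13Z) enoate
Product: 26 (12S)-12-hydroxylabda-8(17),13Z-diene-15,19-dioic acid, via C15 carboxylic acid 25 (not isolated)
Conditions: KOSiMe3, THF, rt; then Bu4NF, THF, rt → 40 °C; EtOAc / cold dil. HCl to pH 4
Reagents that add atoms: none
Why: Potassium trimethylsilanolate cleaves the unhindered C15 methyl ester to its carboxylate, and fluoride then removes the TBS ether and fragments the TMSE ester at silicon with loss of ethene, so the hydroxy diacid is set free as a salt that cannot lactonise and is protonated only at the end.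

Compound list
1 | (+)-podocarpic acid, 12-hydroxypodocarpa-8,11,13-trien-19-oic acid (4β-CO2H, 5α-H, 10β-CH3) | C[C@]12CCC[C@](C)(C(=O)O)[C@@H]1CCc1ccc(O)cc12 | starting material
2 | 2-(trimethylsilyl)ethanol | OCC[Si](C)(C)C | starting material
3 | 2-(trimethylsilyl)ethyl podocarpate | C[C@]12CCC[C@](C)(C(=O)OCC[Si](C)(C)C)[C@@H]1CCc1ccc(O)cc12 | intermediate
4 | ring A diacid: 19-TMSE ester of 8,9-seco-11,12,13,14-tetranorpodocarpane-8,9,19-trioic acid (arm C6H2–C7H2–C8O2H on C5, C9O2H on C10) | OC(=O)CC[C@@H]1[C@](C)(CCC[C@]1(C)C(=O)OCC[Si](C)(C)C)C(=O)O | intermediate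
5 | 8-methyl 19-TMSE diester of the same seco triacid, C9 acid free | COC(=O)CC[C@@H]1[C@](C)(CCC[C@]1(C)C(=O)OCC[Si](C)(C)C)C(=O)O | intermediate
6 | hydroxy ester: C9H2OH on C10, C8 methyl ester, C19 TMSE ester | COC(=O)CC[C@@H]1[C@](C)(CCC[C@]1(C)C(=O)OCC[Si](C)(C)C)CO | intermediate
7 | dimethyl (1-diazo-2-oxopropyl)phosphonate | CC(=O)C(=[N+]=[N-])P(=O)(OC)OC | starting material
8 | hydroxy aldehyde: C8HO at the end of the C5 arm, C9H2OH on C10, C19 TMSE ester (not isolated) | O=CCC[C@@H]1[C@](C)(CCC[C@]1(C)C(=O)OCC[Si](C)(C)C)CO | intermediate
9 | alkynol: but-3-ynyl arm (C6H2–C7H2–C8≡C17H) on C5, C9H2OH on C10, C19 TMSE ester | C#CCC[C@@H]1[C@](C)(CCC[C@]1(C)C(=O)OCC[Si](C)(C)C)CO | intermediate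
10 | alkynyl aldehyde: as 9 with C9HO on C10 | C#CCC[C@@H]1[C@](C)(CCC[C@]1(C)C(=O)OCC[Si](C)(C)C)C=O | intermediate
11 | trimethyl phosphonoacetate | COC(=O)CP(=O)(OC)OC | starting material
12 | enyne ester: methyl (E)-propenoate unit C9H=C11H–C12O2Me on C10, but-3-ynyl arm on C5, C19 TMSE ester | C#CCC[C@@H]1[C@](C)(CCC[C@]1(C)C(=O)OCC[Si](C)(C)C)/C=C/C(=O)OC | intermediate
13 | (Z)-bromoalkenylborane: C8(Br)=C17H–B(9-BBN) with Br and B cis, otherwise as 12 (not isolated) | Br/C(=C\B1C2CCCC1CCC2)CC[C@@H]1[C@](C)(CCC[C@]1(C)C(=O)OCC[Si](C)(C)C)/C=C/C(=O)OC | intermediate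
14 | key-step precursor: 12-methyl 19-TMSE 8-bromo-8,9-seco-13,14,15,16-tetranorlabda-8(17),9(11)E-diene-12,19-dioate | C=C(Br)CC[C@@H]1[C@](C)(CCC[C@]1(C)C(=O)OCC[Si](C)(C)C)/C=C/C(=O)OC | intermediate
15 | key-step product: 12-methyl 19-TMSE 13,14,15,16-tetranorlabd-8(17)-ene-12,19-dioate (5α-H, 9α-H, 10β-CH3) | C=C1CC[C@@H]2[C@](C)(CCC[C@]2(C)C(=O)OCC[Si](C)(C)C)[C@H]1CC(=O)OC | intermediate
16 | C12 N-methoxy-N-methylamide of 15, C19 TMSE ester | C=C1CC[C@@H]2[C@](C)(CCC[C@]2(C)C(=O)OCC[Si](C)(C)C)[C@H]1CC(=O)N(C)OC | intermediate
17 | (trimethylsilyl)acetylene | C#C[Si](C)(C)C | starting material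
18 | TMSE 12-oxo-14-(trimethylsilyl)-15,16-dinorlabd-8(17)-en-13-yn-19-oate | C=C1CC[C@@H]2[C@](C)(CCC[C@]2(C)C(=O)OCC[Si](C)(C)C)[C@H]1CC(=O)C#C[Si](C)(C)C | intermediate
19 | TMSE (12S)-12-hydroxy-14-(trimethylsilyl)-15,16-dinorlabd-8(17)-en-13-yn-19-oate (not isolated) | C=C1CC[C@@H]2[C@](C)(CCC[C@]2(C)C(=O)OCC[Si](C)(C)C)[C@H]1C[C@H](O)C#C[Si](C)(C)C | intermediate
20 | TMSE (12S)-12-hydroxy-15,16-dinorlabd-8(17)-en-13-yn-19-oate | C=C1CC[C@@H]2[C@](C)(CCC[C@]2(C)C(=O)OCC[Si](C)(C)C)[C@H]1C[C@H](O)C#C | intermediate
21 | TMSE (12S)-12-(tert-butyldimethylsilyloxy)-15,16-dinorlabd-8(17)-en-13-yn-19-oate | C=C1CC[C@@H]2[C@](C)(CCC[C@]2(C)C(=O)OCC[Si](C)(C)C)[C@H]1C[C@H](O[Si](C)(C)C(C)(C)C)C#C | intermediate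
22 | methyl chloroformate | COC(=O)Cl | starting material
23 | 15-methyl 19-TMSE (12S)-12-(tert-butyldimethylsilyloxy)-16-norlabd-8(17)-en-13-yne-15,19-dioate | C=C1CC[C@@H]2[C@](C)(CCC[C@]2(C)C(=O)OCC[Si](C)(C)C)[C@H]1C[C@H](O[Si](C)(C)C(C)(C)C)C#CC(=O)OC | intermediate
24 | 15-methyl 19-TMSE (12S,13Z)-12-(tert-butyldimethylsilyloxy)labda-8(17),13-diene-15,19-dioate | C=C1CC[C@@H]2[C@](C)(CCC[C@]2(C)C(=O)OCC[Si](C)(C)C)[C@H]1C[C@H](O[Si](C)(C)C(C)(C)C)/C(C)=C\C(=O)OC | intermediate
25 | (12S,13Z)-12-(tert-butyldimethylsilyloxy)labda-8(17),13-diene-15,19-dioic acid 19-TMSE ester (not isolated) | C=C1CC[C@@H]2[C@](C)(CCC[C@]2(C)C(=O)OCC[Si](C)(C)C)[C@H]1C[C@H](O[Si](C)(C)C(C)(C)C)/C(C)=C\C(=O)O | intermediate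
26 | (4S,5R,9S,10R,12S,13Z)-12-hydroxylabda-8(17),13-diene-15,19-dioic acid (CNP0144045.1) | C=C1CC[C@@H]2[C@](C)(CCC[C@]2(C)C(=O)O)[C@H]1C[C@H](O)/C(C)=C\C(=O)O | target

Total step count: 16. Longest linear sequence: 16 steps, from podocarpic acid 1 to 26.

Steps most likely to fail

1. Step 9 (ring B closure). The alkenylnickel may be protonated before it reaches the hindered C9 (hydrodebromination), the alkenyl unit may couple with itself, or the cathode may reduce the enoate directly. Fallback: it sets out from 14 and returns at 15 by a tin hydride radical chain (Bu3SnH added slowly, AIBN, benzene, 80 °C). The C8 alkenyl radical should close 6-exo onto C9 through the same chair-like arrangement, and the C11 radical next to the ester takes hydrogen from tin. This fallback makes no new compound (F0).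

2. Step 5 (ester to alkyne in one flask). The ester may be reduced past the aldehyde stage, or the hydroxy aldehyde may be held as a seven-membered lactol that reacts slowly with the diazophosphonate anion. Fallback: it sets out from 6 and returns at 9. MeNH(OMe)·HCl and i-PrMgCl in THF convert the C8 methyl ester into the C8 N-methoxy-N-methylamide F1. Reduction with i-Bu2AlH in THF at −78 °C stops at aldehyde 8 because of the chelated intermediate. Aldehyde 8 is then isolated and treated with 7 and K2CO3 in MeOH to give 9.

3. Step 16 (release of the hydroxy diacid). Cleavage of the β,β-disubstituted conjugated methyl ester may be slow, the 13Z alkene may drift under prolonged base, or the ring may close to the lactone during acidification. Fallback: it sets out from 24 and returns at 26. HF·pyridine in THF (0 °C → rt) removes the TBS group, and the Z-hydroxy ester should close at once to the 15,12-butenolide 19-TMSE ester F2, a neutral compound that can be purified. LiOH in THF–H2O at 0 °C opens the lactone to the lithium salt of the 12-hydroxy C15 acid 19-TMSE ester F3. This salt is kept basic and treated with Bu4NF to remove the TMSE group, followed by the same cold work-up at pH 4. The C15 ester is thus removed by intramolecular acyl transfer and a fast lactone opening, and fluoride never meets the butenolide, whose C12 hydrogen could epimerise.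

Further compounds
F0 | step 9 | none | none
F1 | step 5 | C8 N-methoxy-N-methylamide with C9H2OH on C10 and C19 TMSE ester | CON(C)C(=O)CC[C@@H]1[C@](C)(CCC[C@]1(C)C(=O)OCC[Si](C)(C)C)CO
F2 | step 16 | TMSE (12S)-labda-8(17),13-dien-15,12-olid-19-oate (butenolide) | C=C1CC[C@@H]2[C@](C)(CCC[C@]2(C)C(=O)OCC[Si](C)(C)C)[C@H]1C[C@@H]1OC(=O)C=C1C
F3 | step 16 | (12S,13Z)-12-hydroxylabda-8(17),13-diene-15,19-dioic acid 19-TMSE ester | C=C1CC[C@@H]2[C@](C)(CCC[C@]2(C)C(=O)OCC[Si](C)(C)C)[C@H]1C[C@H](O)/C(C)=C\C(=O)O
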